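**Retrosynthetic overview**

- The strategy rests on the upper flavan: its C3 is a bare CH2 and its C4 is a benzylic methine bonded to C8 of ring D of the epigallocatechin unit, the carbon between O1 and the 7-oxygen. A C4 radical therefore has no β-oxygen to expel, and C8 can be marked by bromine.
- The C4–C8 bond is cut to a flavan-4-ol (radical precursor) and an 8-bromo-epigallocatechin ether, two electrophile-derived partners joined by nickel/photoredox deoxygenative arylation.
- Upper unit: ring C is closed first on ring A as a chromone, ring B is then attached at C2 by enantioselective conjugate addition (sets 2S), and the ketone is reduced.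
- Lower unit: (−)-epigallocatechin is bought with rings D, F and E and its (2R,3R) centres intact, then perbenzylated and brominated at C8.
- End game: C4–C8 union (sets 4R, 2,4-trans), then removal of nine benzyl ethers.

Key step: step 8

Remark on the chemistry: the (R) antipode of the tert-butyl pyridine–oxazoline ligand is assumed to give the (2S) flavanone in step 3. If the first run shows the opposite sense (checked by debenzylating a sample to butin and comparing the sign of rotation with the (2S) series), the other antipode is used and nothing else changes.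

**Route**

Step 1
Reactants: 1 2',4'-dihydroxyacetophenone
Product: 2 4'-benzyloxy-2'-hydroxyacetophenone
Conditions: BnBr (1.05 equiv), K2CO3, acetone, reflux
Reagents that add atoms: benzyl bromide, BrCc1ccccc1
Why: Williamson etherification should be selective for the 4-hydroxyl because the 2-hydroxyl is hydrogen-bonded to the ketone and far less nucleophilic.

Step 2
Reactants: 2 4'-benzyloxy-2'-hydroxyacetophenone
Product: 4 7-benzyloxychromone, via enaminone 3 (not isolated)
Conditions: Me2NCH(OMe)2, toluene, 100 °C; then conc. HCl, CH2Cl2, 40 °C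
Reagents that add atoms: N,N-dimethylformamide dimethyl acetal, COC(OC)N(C)C
Why: Enaminone condensation at the acetyl methyl, then acid-promoted addition of the phenol to the β-carbon with loss of dimethylamine, is the standard enaminone route to chromones unsubstituted at C2 and C3 and closes ring C on ring A.

Step 3
Reactants: 4 7-benzyloxychromone; 5 3,4-bis(benzyloxy)phenylboronic acid (2 equiv)
Product: 6 (2S)-7-benzyloxy-2-[3,4-bis(benzyloxy)phenyl]chroman-4-one
Conditions: Pd(OCOCF3)2 (5 mol %), (R)-4-tert-butyl-2-(pyridin-2-yl)-4,5-dihydrooxazole (6 mol %), NH4PF6 (30 mol %), H2O (5 equiv), ClCH2CH2Cl, 60 °C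
Reagents that add atoms: none
Why: Hayashi–Miyaura-type asymmetric conjugate addition of an arylboronic acid to a chromone under cationic divalent palladium catalysis attaches ring B at C2; the chiral pyridine–oxazoline ligand selects the enone face in the aryl migratory insertion and so sets C2 as (S), and water protonates the palladium enolate before β-hydride elimination to the flavone can occur.

Step 4
Reactants: 6 (2S)-7-benzyloxy-2-[3,4-bis(benzyloxy)phenyl]chroman-4-one
Product: 7 (2S,4S)-7-benzyloxy-2-[3,4-bis(benzyloxy)phenyl]chroman-4-ol (2,4-cis)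
Conditions: NaBH4, THF/MeOH, 0 °C
Reagents that add atoms: none
Why: Borohydride reduction of a flavanone by axial hydride delivery should give the equatorial carbinol cis to the equatorial 2-aryl group; this C4 configuration is of no consequence because C4 becomes planar in step 8.

Step 5
Reactants: 8 (−)-epigallocatechin
Product: 9 (2R,3R)-5,7-bis(benzyloxy)-2-[3,4,5-tris(benzyloxy)phenyl]chroman-3-ol
Conditions: BnBr (5.2 equiv), K2CO3, DMF, argon, −10 °C to rt
Reagents that add atoms: benzyl bromide, BrCc1ccccc1
Why: Williamson etherification by carbonate alkylates only the five phenoxides and leaves the much less acidic 3-hydroxyl free, while degassed, cold conditions limit base-induced C2 epimerisation and oxidation of the pyrogallol ring E.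

Step 6
Reactants: 9 (2R,3R)-5,7-bis(benzyloxy)-2-[3,4,5-tris(benzyloxy)phenyl]chroman-3-ol
Product: 10 (2R,3R)-8-bromo-5,7-bis(benzyloxy)-2-[3,4,5-tris(benzyloxy)phenyl]chroman-3-ol
Conditions: NBS (1.0 equiv), CH2Cl2, −78 °C to 0 °C
Reagents that add atoms: N-bromosuccinimide, O=C1CCC(=O)N1Br
Why: Electrophilic aromatic bromination should occur on ring D, the most electron-rich arene, and at C8 rather than C6, as is usual for benzylated flavan-3-ols treated with one equivalent of NBS in the cold, since C6 is flanked by two benzyloxy groups.

Step 7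
Reactants: 10 (2R,3R)-8-bromo-5,7-bis(benzyloxy)-2-[3,4,5-tris(benzyloxy)phenyl]chroman-3-ol
Product: 11 (2R,3R)-8-bromo-3,5,7-tris(benzyloxy)-2-[3,4,5-tris(benzyloxy)phenyl]chroman
Conditions: NaH, BnBr, Bu4NI (cat.), DMF, 0 °C to rt
Reagents that add atoms: benzyl bromide, BrCc1ccccc1
Why: Williamson etherification of the secondary alkoxide caps the 3-hydroxyl so that it cannot condense with the benzoxazolium salt or bind nickel in step 8; the aryl bromide and the two stereocentres are inert to NaH.

Step 8
Reactants: 7 (2S,4S)-7-benzyloxy-2-[3,4-bis(benzyloxy)phenyl]chroman-4-ol (1.7 equiv); 11 (2R,3R)-8-bromo-3,5,7-tris(benzyloxy)-2-[3,4,5-tris(benzyloxy)phenyl]chroman (1.0 equiv)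
Product: 13 nona-O-benzyl (4→8) biflavan [(2S,4R)-7-benzyloxy-2-(3,4-bis(benzyloxy)phenyl)chroman-4-yl bonded through C4 to C8 of the (2R,3R)-hexa-O-benzyl-epigallocatechin unit], via benzoxazoline adduct 12 (not isolated)
Conditions: 7, 5,7-di-tert-butyl-3-phenylbenzoxazolium BF4 (1 equiv per 7), pyridine, MTBE, rt, pyridinium salt filtered off; then 11, [Ir(ppy)2(dtbbpy)]PF6 (1.5 mol %), NiBr2·dtbbpy (10 mol %), quinuclidine (1.75 equiv), MTBE/DMA, blue LEDs (450 nm), rt
Reagents that add atoms: 5,7-di-tert-butyl-3-phenylbenzoxazolium tetrafluoroborate, CC(C)(C)c1cc(C(C)(C)C)c2oc[n+](-c3ccccc3)c2c1.F[B-](F)(F)F (its atoms are carried only by intermediate 12; none remain in 13)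
Why: Proposed new method: the closest known reaction type is the nickel/photoredox deoxygenative arylation of alcohols, activated as benzoxazolium adducts, with aryl bromides, extended here to a secondary flavan-4-yl radical and an electron-rich aryl bromide flanked by two ortho oxygens, a pairing outside the demonstrated scope. The photoexcited iridium complex oxidises the aminal nitrogen of 12, quinuclidine removes the acidified aminal C–H, and β-scission of the C4–O bond expels the benzoxazolone and a planar C4 benzylic radical that is conjugated with ring A and cannot fragment further because C3 is CH2. Zerovalent nickel inserts into the C8–Br bond of 11, the divalent aryl nickel bromide traps the radical to give a trivalent alkyl(aryl)nickel species, reductive elimination forms the C4–C8 bond, and the monovalent nickel bromide is returned to zerovalent nickel by the reduced photocatalyst; no ring is closed in this step. The only new stereocentre, upper C4, should be set (R), that is 2,4-trans, by the substrate: with the C2 aryl group pseudo-equatorial on the half-chair of ring C, the bulky aryl nickel unit binds and eliminates on the pseudo-axial face syn to the axial C2–H, avoiding the peri clash with C5–H that a pseudo-equatorial C4 substituent would suffer, and reversible radical capture at nickel should funnel material through this lower-energy pathway. The step needs C8 rather than C6 bonding and no oligomerisation; both are secured because the bond can form only where the bromine sits and because C4 is never a cation, so Friedel–Crafts attack at the free C6 is excluded.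

Step 9
Reactants: 13 nona-O-benzyl (4→8) biflavan
Product: 14 CNP0211965.1, (2S,4R)-7,3',4'-trihydroxyflavan-(4→8)-(−)-epigallocatechin
Conditions: H2 (1 atm), Pd(OH)2/C, THF/MeOH/H2O, rt, degassed work-up
Reagents that add atoms: none
Why: Catalytic hydrogenolysis should cleave all nine benzyl ethers (eight aryl, one alkyl) under neutral conditions that leave the pyran C–O bonds, the C4–C8 bond and all four stereocentres untouched.

**Compound list**

1 | 2',4'-dihydroxyacetophenone | CC(=O)c1ccc(O)cc1O | starting material
2 | 4'-benzyloxy-2'-hydroxyacetophenone | CC(=O)c1ccc(OCc2ccccc2)cc1O | intermediate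
3 | (E)-1-(4-benzyloxy-2-hydroxyphenyl)-3-(dimethylamino)prop-2-en-1-one (enaminone, not isolated) | CN(C)/C=C/C(=O)c1ccc(OCc2ccccc2)cc1O | intermediate
4 | 7-benzyloxychromone | O=c1ccoc2cc(OCc3ccccc3)ccc12 | intermediate
5 | 3,4-bis(benzyloxy)phenylboronic acid | OB(O)c1ccc(OCc2ccccc2)c(OCc2ccccc2)c1 | starting material
6 | (2S)-7-benzyloxy-2-[3,4-bis(benzyloxy)phenyl]chroman-4-one | c1ccccc1COc1ccc2c(c1)O[C@H](c1ccc(OCc3ccccc3)c(OCc3ccccc3)c1)CC2=O | intermediate
7 | (2S,4S)-7-benzyloxy-2-[3,4-bis(benzyloxy)phenyl]chroman-4-ol (2,4-cis) | c1ccccc1COc1ccc2c(c1)O[C@H](c1ccc(OCc3ccccc3)c(OCc3ccccc3)c1)C[C@@H]2O | intermediate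
8 | (−)-epigallocatechin, (2R,3R) | Oc1cc(O)c2c(c1)O[C@H](c1cc(O)c(O)c(O)c1)[C@H](O)C2 | starting material
9 | (2R,3R)-5,7-bis(benzyloxy)-2-[3,4,5-tris(benzyloxy)phenyl]chroman-3-ol | c1ccccc1COc1cc(OCc3ccccc3)c2c(c1)O[C@H](c1cc(OCc3ccccc3)c(OCc3ccccc3)c(OCc3ccccc3)c1)[C@H](O)C2 | intermediate
10 | (2R,3R)-8-bromo-5,7-bis(benzyloxy)-2-[3,4,5-tris(benzyloxy)phenyl]chroman-3-ol | Brc1c(OCc3ccccc3)cc(OCc3ccccc3)c2c1O[C@H](c1cc(OCc3ccccc3)c(OCc3ccccc3)c(OCc3ccccc3)c1)[C@H](O)C2 | intermediate
11 | (2R,3R)-8-bromo-3,5,7-tris(benzyloxy)-2-[3,4,5-tris(benzyloxy)phenyl]chroman | Brc1c(OCc3ccccc3)cc(OCc3ccccc3)c2c1O[C@H](c1cc(OCc3ccccc3)c(OCc3ccccc3)c(OCc3ccccc3)c1)[C@H](OCc1ccccc1)C2 | intermediate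
12 | 5,7-di-tert-butyl-3-phenyl-2-(flavan-4-yloxy)-2,3-dihydrobenzoxazole, the adduct of 7 at its C4 oxygen (aminal carbon unassigned, not isolated) | c1ccccc1COc1ccc2c(c1)O[C@H](c1ccc(OCc3ccccc3)c(OCc3ccccc3)c1)C[C@@H]2OC1Oc2c(C(C)(C)C)cc(C(C)(C)C)cc2N1c1ccccc1 | intermediate
13 | nona-O-benzyl (4→8) biflavan, upper unit (2S,4R), lower unit (2R,3R) | c1ccccc1COc1ccc2c(c1)O[C@H](c1ccc(OCc3ccccc3)c(OCc3ccccc3)c1)C[C@H]2c1c(OCc3ccccc3)cc(OCc3ccccc3)c2c1O[C@H](c1cc(OCc3ccccc3)c(OCc3ccccc3)c(OCc3ccccc3)c1)[C@H](OCc1ccccc1)C2 | intermediate
14 | CNP0211965.1, (2S,4R)-7,3',4'-trihydroxyflavan-(4→8)-(−)-epigallocatechin | Oc1ccc2c(c1)O[C@H](c1ccc(O)c(O)c1)C[C@H]2c1c(O)cc(O)c2c1O[C@H](c1cc(O)c(O)c(O)c1)[C@H](O)C2 | target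

**Step count**

Total: 9 steps. Longest linear sequence: 6 steps (1, 2, 3, 4, 8, 9) from 2',4'-dihydroxyacetophenone; the lower unit is a three-step branch (5, 6, 7).

**Steps most likely to fail**

Step 8 (Proposed new method). What may go wrong: oxidative addition of zerovalent nickel into the crowded, electron-rich C8–Br bond and the subsequent reductive elimination may be too slow. The C4 radical would then be lost to dimerisation or hydrogen-atom capture, or the facial selectivity at C4 may be poor. The fallback is known cationic chemistry and sets out from flavan-4-ol 7 and the unbrominated pentabenzyl ether 9, used in three- to fourfold excess. TMSOTf in CH2Cl2 at −78 to −40 °C ionises 7 to the C4 benzylic cation, which is stabilised by O1 and the para 7-benzyloxy group. Ring D of 9 attacks it in a Friedel–Crafts alkylation, preferentially through C8 and along the pseudo-axial trajectory, to give the octa-O-benzyl (4→8) biflavan with a free 3-hydroxyl F1. The C6-linked isomer, the price of this fallback, is removed by chromatography. Hydrogenolysis of F1 under the conditions of step 9 returns to the route at 14.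

Step 3. What may go wrong: protodeboronation of the electron-rich boronic acid may outrun a sluggish insertion into the electron-rich chromone, or the enantioselectivity may be insufficient. The fallback sets out from acetophenone 2. Claisen–Schmidt condensation with commercial 3,4-bis(benzyloxy)benzaldehyde (KOH, EtOH) should give the 2'-hydroxychalcone F2. Oxa-Michael cyclisation (NaOAc, EtOH, reflux) should give the racemic flavanone F3. Asymmetric transfer hydrogenation with kinetic resolution, using RuCl(p-cymene)[(S,S)-TsDPEN] and HCO2H/Et3N, is expected to reduce the (2S) ketone faster, by the usual aryl ketone model that delivers the (4S) carbinol. This gives the cis alcohol directly and leaves the (2R)-flavanone F4, which is separated. The fallback returns to the route at 7.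

Step 9. What may go wrong: the catalyst may stall before all nine benzyl groups are removed (poisoning by traces of nickel, amine or bromide from step 8), the benzylic C2–O1 bonds may be over-reduced, or the pyrogallol ring may oxidise during isolation. The fallback sets out from 13 and replaces hydrogenolysis by Lewis-acid debenzylation: BCl3 with pentamethylbenzene as benzyl cation scavenger, CH2Cl2, −78 °C. It returns directly at 14 and makes no new compound. The interflavan bond should tolerate the acid because the 5-deoxy upper unit forms its C4 cation reluctantly; ring opening at C2–O1 is the point to watch.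

**Further compounds**

F1 | step 8 | octa-O-benzyl (4→8) biflavan with free 3-hydroxyl, upper unit (2S,4R), lower unit (2R,3R) | c1ccccc1COc1ccc2c(c1)O[C@H](c1ccc(OCc3ccccc3)c(OCc3ccccc3)c1)C[C@H]2c1c(OCc3ccccc3)cc(OCc3ccccc3)c2c1O[C@H](c1cc(OCc3ccccc3)c(OCc3ccccc3)c(OCc3ccccc3)c1)[C@H](O)C2
F2 | step 3 | (E)-4'-benzyloxy-2'-hydroxy-3,4-bis(benzyloxy)chalcone | O=C(/C=C/c1ccc(OCc2ccccc2)c(OCc2ccccc2)c1)c1ccc(OCc2ccccc2)cc1O
F3 | step 3 | racemic 7-benzyloxy-2-[3,4-bis(benzyloxy)phenyl]chroman-4-one | O=C1CC(c2ccc(OCc3ccccc3)c(OCc3ccccc3)c2)Oc2cc(OCc3ccccc3)ccc12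
F4 | step 3 | (2R)-7-benzyloxy-2-[3,4-bis(benzyloxy)phenyl]chroman-4-one, left unreduced | c1ccccc1COc1ccc2c(c1)O[C@@H](c1ccc(OCc3ccccc3)c(OCc3ccccc3)c1)CC2=O
F0 | step 9 | none | none
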